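1. For the flask I reckoned 0.750: free base plus scavenger charged, over twice the electrophile charged, the acid budget. The twice came from my own picture: each electrophile turned takes one nucleophile and gives one acid, which binds a second nucleophile as protonated nucleophile. Below 1, I treated the acid sinks as the limiting reagent, with the crossing at that fraction reacted.

| flask | electrophile | free base | protonated nucleophile | scavenger | protic impurity | remark | time |
|---|---|---|---|---|---|---|---|
| ochre | 28 mM | 28 mM | 28 mM | 14 mM | 28 mM | run made earlier |  |
| green | 28 mM | 28 mM | 110 mM | 14 mM | 28 mM | run made earlier |  |
| amber | 14 mM | 28 mM | 56 mM | 14 mM | 28 mM | run made earlier |  |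
| flask | 28 mM | 28.0 mM | 56.0 mM | 14.0 mM | 28.0 mM |  | 10 d |

| run | time / d | electrophile / % | target / % |
|---|---|---|---|
| ochre | 1.67 | 47 | 25 |
| ochre | 3.00 | 39 | 14 |
| ochre | 5.00 | 30 | 7 |
| ochre | 6.00 | 27 | 4 |
| green | 0.833 | 49 | 30 |
| green | 2.00 | 31 | 23 |
| green | 4.00 | 17 | 12 |
| green | 6.00 | 12 | 4 |
| amber | 1.67 | 26 | 36 |
| amber | 3.00 | 11 | 20 |
| amber | 5.00 | 2 | 8 |
| amber | 6.00 | 2 | 7 |

(each reading ± 2 percentage points)

1. part of the electrophile that has reacted at 10 d
2. share of the unused nucleophile that is free and not bound as protonated nucleophile, at 10 d

- the numbers in the tables scatter with a standard deviation of 2 percentage points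
- what has gone from electrophile into another species counts as reacted, even if it can come back
- the earlier runs do not show how much of nucleophile is bound; that part of a forecast is a guess

2. High extreme: the amber run had a budget of 1.50, more than the flask's, and kept 2% electrophile at 5.00 d.
3. Low extreme: I read the budget as a hard stop, which put the reacted part at 75.0%.
4. Between them: the green run shared the flask's budget, yet had used 88.0% at 6.00 d, more than the crossing. The stop therefore leaked, so I committed to about that figure for the flask, a little under the forecast.
5. The forecast gave 90% reacted and 8% free, reasoning that “it should behave nearly like green”.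
6. The flask gave 87.5% reacted and 4.16% free, both within the margins.

    electrophile + nucleophile → acid set free + target (k = 0.0320 /M/min)
    nucleophile + acid set free ⇌ protonated nucleophile, settled at all times (K = 5500 /M)
    acid set free + free base ⇌ salt of the base, settled at all times (K = 6.60 × 10⁵ /M)
    electrophile + acid set free ⇌ idle adduct, settled at all times (K = 99.0 /M)
    acid set free + scavenger → scavenged by-product (k = 0.510 /M/min)
    protic impurity + free base → quenched reagent (k = 0.0160 /M/min)
    target → over-reaction product (k = 5.20 × 10⁻⁴ /min)

7. Electrophile used stood at 67.6% at 2.50 d and 79.6% at 5.00 d, so the flask passed its crossing of 75.0% between those times. One charge that fell short of the forecast was the neighbour with 70 mM electrophile: it had a budget of 0.300 and reached 71.8%, less than the forecast's 90%, with 24.1% standing as idle adduct.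

(The data come from a simulation with constants of no real substance.)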